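Lignan numbering is used throughout: C7 is the ring ArCH–O carbon, C8 the ring CH bearing C9 (the CH2O–acyl carbon), C8' the ring CH bearing the carbinol carbon C7', and C9' the ring OCH2. Ar = 4-(tert-butyldimethylsilyloxy)-3-methoxyphenyl. Compound numbers are those of the steps below.

## The problem

The target 16 is a 7,9'-epoxylignan: one tetrahydrofuran ring (O, C7, C8, C8', C9') carrying a guaiacyl group on C7, a p-coumaroyloxymethyl group (C9) on C8 and a guaiacyl carbinol (C7') on C8'. It has four contiguous stereocentres (7S, 8R, 7'S, 8'R), with the C7 aryl trans to C9 and C9 cis to C7'. The hardest centre is C7', which lies outside the ring and is controlled in an open chain only weakly by C8'. If O7' is tied to C9 in a second five-membered ring, that ring must be cis-fused and C7' becomes a ring stereocentre. The molecule does not tolerate rough treatment: the 4-hydroxybenzylic alcohol at C7' and the benzylic ether at C7 ionise in acid (quinone methides, closure of the C7'–OH/C9–OH pair to a furofuran). The E-cinnamate ester excludes hydrides, hydrogenolysis and strong base once it is in place, and three phenols must be unmasked together at the end. The enabling feature is that C9–C8–C8'–C9' is a succinate unit flanked by two identical ArCH–O carbons, C7 and C7'. If C9 and C9' are both raised to the carboxyl level and joined to O7' and O7, the molecule becomes a C2-symmetric, cis-fused bislactone, whose four stereocentres are two symmetry-related pairs made by the same reaction. The price is that the two halves must be told apart again afterwards, and that the primary C9 hydroxyl must be acylated in the presence of the secondary C7' hydroxyl.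

## Retrosynthesis

**16 to 11 and 14.** The three phenolic O–Si bonds of 15 and then its ester bond C9O–C(=O) are cut, giving diol 11 and silylated p-coumaric acid 14. The ester is introduced as late as possible because it survives none of the reductions. One silyl type on all three phenols allows a single buffered fluoride step and avoids hydrogenolysis, which would also reduce the alkene and the benzylic C–O bonds. The forward acylation must prefer the primary C9 hydroxyl over the hindered benzylic C7' hydroxyl, under neutral conditions.

**11 to 10.** C9 is raised to the carboxyl level and closed onto O7', giving lactone–tetrahydrofuran 10. This hides both free hydroxyls in one group and locks the C8/C8' cis relationship and the C7' configuration in a rigid bicycle. Forward, only the acyl C–O bond is broken by LiBH4, so C7' keeps its configuration.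

**10 to 8 (through 9).** C9' is raised to the carbonyl level as well. The precursor is bislactone 8, whose C2 axis exchanges C7/C7', C8/C8' and C9/C9'. The four stereocentres become two equivalent pairs, and either lactone gives the same lactol 9 on reduction, so no site selectivity is needed. What is asked of the forward reactions is mono- rather than double reduction with i-Bu2AlH, followed by deoxygenation of the lactol without ionising the benzylic C–O bonds.

**8 to 2 and two molecules of 4 (through 5, 6 and 7).** The bonds C7–C8 and C7'–C8' and the two lactone bonds O7–C9' and O7'–C9 are cut. The succinate core becomes the bis-silyl ketene acetal 2 and each half becomes silyl vanillin 4. Against cuts through the ring C–O bonds or a single aldol, this one removes both aryl carbinols and all four stereocentres at once and leaves two one-step building blocks. The forward step must control the aldehyde face and the relative topicity in two successive aldol additions (via 5 and 6), and both hydroxyls must then lactonise (via 7).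

**2 to 1, 4 to 3, 14 to 12.** Furan 2 comes from succinic anhydride 1 by double O-silylation, aldehyde 4 from vanillin 3, and acid 14 from p-coumaric acid 12 through the bis-silyl compound 13.

## Roads not taken

**Alternative 1:** The cut is through C7–C8 and C8'–C9', the two C–C bonds that close the tetrahydrofuran onto a preformed lactone ring.
- Forward step: CsF removes silicon and chloride from chloro ether A3, and the resulting carbonyl ylide A4 adds across C8=C8' of butenolide A2 anti to the C7' aryl, giving furofuranone A1, the allyl-protected counterpart of 10.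
- Merits: A1 arrives with C9 and C9' already at different oxidation levels, so the statistical mono-reduction of the chosen plan is not needed. The end game after the key step is shorter (reduction, acylation, deallylation with zerovalent palladium). In this respect the road is better.
- Weak points: the only source of absolute configuration is C7' of A2, whose hydrogen is benzylic and γ to the lactone carbonyl. Basic fluoride can deprotonate it to the aromatic furanolate and racemise it.
- Weak points: A3 is an α-chloro ether of an electron-rich benzaldehyde and ionises easily.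
- Weak points: both the regiochemistry (ArCH to C8, not C8') and the exo placement of the C7 aryl must go one way, and non-stabilised carbonyl ylides are not reliably selective on either count.
- Comparison: the chosen plan sets against the shorter end game that all four stereocentres come from one catalyst-controlled operation on two one-step building blocks, and that its symmetric product is easy to purify. It pays with steps 4 and 5.

**Alternative 2:** The cut is through C8–C9 and C8'–C7', made together as a cyclobutanone.
- Forward step: dichloroketene A7 (from Cl3CCOCl and Zn–Cu) adds to C8=C8' of dihydrofuran A6 anti to the aryl, giving dichlorocyclobutanone A5.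
- Merits: C7 would be set by an established catalytic asymmetric Heck arylation, which is firmer ground than the enantiocontrol of the chosen key step. The suprafacial ketene addition guarantees the C8/C8' cis relationship.
- Weak points: A5 lacks the second aryl group and the C7' oxygen, and C9 and C7' are bonded to each other. Dechlorination, arylation at C7' with stereocontrol and a regioselective Baeyer–Villiger insertion between C9 and C7' would be needed before a lactone of type 10 is reached.
- Weak points: the two alkene carbons of A6 differ only through the remote aryl group, so the regiochemistry of the cycloaddition is unbiased.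
- Weak points: A6 is a cyclic bis-allylic ether. O-acylation by A7 followed by a zwitterionic Claisen-type ring expansion competes with the (2+2) addition.
- Comparison: this road is several steps longer and sets only the ring stereocentres in its key step. The chosen plan delivers both aryl carbinols and all four centres at once.

**Alternative 3:** The cut is through C7'–C8' and the lactone bond O7'–C9.
- Forward step: SmI2 (divalent samarium) reduces aldehyde 4 to its ketyl, which adds to C8' of dihydrofuran ester A9. Protonation at C8 and lactonisation onto the C9 ester give furofuranone A8, which is compound 10 itself.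
- Merits: the road shares aldehyde 4, ends directly at 10 without a statistical step, and rests on a well-known reaction type. In step count from 10 onward it equals the chosen plan, and before 10 it is shorter if A9 is at hand.
- Weak points: ketyls of electron-rich aryl aldehydes are stabilised, add slowly to β-substituted enoates and tend to pinacol coupling.
- Weak points: the trivalent samarium enolate at C8 has the ring oxygen on C7 in the β-position, so β-elimination would open the ring.
- Weak points: three stereocentres, among them the difficult C7', would be set by substrate control from C7 alone.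
- Weak points: A9 must be made as a single enantiomer, and its C7–H (benzylic and γ to the ester) is prone to racemisation and aromatisation to the furan.
- Comparison: the chosen plan is weaker in its end game but sets C7' in the same catalyst-controlled event as C7, which is where Alternative 3 is weakest.

Key step: step 3

Assumption: (S)-BINOL is taken as the ligand enantiomer that exposes the Si face of the aryl aldehyde, by analogy with Ti(OiPr)4/BINOL-catalysed additions to aromatic aldehydes; should the sense prove opposite, (R)-BINOL is used with no other change.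

## Route

Step 1
Reactants: 1 succinic anhydride
Product: 2 2,5-bis(trimethylsilyloxy)furan
Conditions: Me3SiCl, Et3N, ZnCl2 (cat.), MeCN, 20 °C; distillation
Reagents that add atoms: chlorotrimethylsilane, C[Si](C)(C)Cl
Why: Double O-silylation of the anhydride under soft enolisation gives the aromatic bis-silyl ketene acetal; this is the known preparation of 2, which is distilled and kept dry.

Step 2
Reactants: 3 vanillin
Product: 4 4-(tert-butyldimethylsilyloxy)-3-methoxybenzaldehyde
Conditions: t-BuMe2SiCl, imidazole, DMF, 20 °C
Reagents that add atoms: tert-butyldimethylsilyl chloride, CC(C)(C)[Si](C)(C)Cl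
Why: Standard phenol silylation; the aryl silyl ether should withstand Lewis acids at low temperature, dilute acid and hydride reagents and is removed last by fluoride.

Step 3
Reactants: 2 2,5-bis(trimethylsilyloxy)furan; 4 4-(tert-butyldimethylsilyloxy)-3-methoxybenzaldehyde (2.2 equiv)
Product: 8 (1S,4S,5S,8S)-4,8-bis[4-(tert-butyldimethylsilyloxy)-3-methoxyphenyl]-3,7-dioxabicyclo[3.3.0]octane-2,6-dione, via mono-aldol silyl ketene acetal 5 (not isolated), via bis-aldol anhydride 6 (not isolated), via hydroxy lactone acid 7 (not isolated)
Conditions: Ti(OiPr)4 (20 mol%), (S)-BINOL (20 mol%), 4 Å MS, Et2O, −20 → 0 °C; then 1 M HCl, THF, 20 °C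
Reagents that add atoms: none
Why: Proposed new method: the closest known reactions are the TiCl4-promoted double aldol–lactonisation of 2 with aryl aldehydes (racemic) and the Ti(OiPr)4/BINOL-catalysed Mukaiyama aldol addition of silyl ketene acetals to aryl aldehydes, and their combination on a bis(silyloxy)furan has not been shown. C3 of 2 (C8) adds to the catalyst-bound aldehyde through an open transition state, the Me3Si group passes to the aldolate oxygen and frees the catalyst, and C4 (C8') of the remaining silyl ketene acetal 5 adds to a second aldehyde to give anhydride 6. The catalyst selects the Si face of each aldehyde (C7, C7'); the syn topicity that such catalysts favour with substituted ketene silyl acetals places each aryl trans to the neighbouring carboxyl carbon (exo in the product) and so fixes C8 and C8' relative to C7 and C7'. In the second addition the C8 side chain of 5 shields one face, so C8' forms trans to it, which is also the sense the catalyst asks for. Aqueous HCl removes the Me3Si ethers, the C7 hydroxyl opens the anhydride at C9' by 5-exo-trig acyl substitution to lactone acid 7, and the C7' hydroxyl closes onto the C9 acid in the same 5-exo-trig mode, cis fusion being the only one open to two five-membered rings. The step needs enantiofacial and syn selectivity in both additions; because two catalyst-controlled events build one C2-symmetric product, mismatched material ends up as diastereomers, and an adduct with the wrong C8/C8' relationship cannot close the second lactone and is removed as an acid, so 8 should be enriched beyond the selectivity of a single addition.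

Step 4
Reactants: 8 (1S,4S,5S,8S)-4,8-diaryl-3,7-dioxabicyclo[3.3.0]octane-2,6-dione
Product: 9 (1S,4S,5S,8S)-4,8-diaryl-6-hydroxy-3,7-dioxabicyclo[3.3.0]octan-2-one (lactol, both anomers at C6)
Conditions: i-Bu2AlH (1.0 equiv), CH2Cl2, −78 °C; aq. potassium sodium tartrate
Reagents that add atoms: none
Why: Lactone-to-lactol reduction with i-Bu2AlH, whose tetrahedral aluminium hemiacetal persists at −78 °C; the two lactones of 8 are homotopic, so either gives 9, and only mono- against double reduction has to be controlled (one equivalent, slow addition, recovery of 8).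

Step 5
Reactants: 9 lactol
Product: 10 (1S,4S,5R,8S)-4,8-bis[4-(tert-butyldimethylsilyloxy)-3-methoxyphenyl]-3,7-dioxabicyclo[3.3.0]octan-2-one
Conditions: Et3SiH, BF3·OEt2, CH2Cl2, −78 → −40 °C
Reagents that add atoms: none
Why: Ionic hydrogenation of a lactol: BF3·OEt2 ionises the hemiacetal to the cyclic oxocarbenium ion, which Et3SiH reduces to the ring CH2 (C9'); no stereocentre is touched and the lactone is inert at this temperature.

Step 6
Reactants: 10 lactone–tetrahydrofuran
Product: 11 (S)-[4-(tert-butyldimethylsilyloxy)-3-methoxyphenyl][(3R,4R,5S)-5-[4-(tert-butyldimethylsilyloxy)-3-methoxyphenyl]-4-(hydroxymethyl)oxolan-3-yl]methanol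
Conditions: LiBH4, THF, 0 → 20 °C; aq. NH4Cl
Reagents that add atoms: none
Why: LiBH4 reduction of a γ-lactone to the 1,4-diol; only the acyl C–O bond is cleaved, so the C7' hydroxyl is released with its configuration intact, and aryl silyl ethers and the benzylic ether are stable to the reagent.

Step 7
Reactants: 12 p-coumaric acid
Product: 14 (E)-3-[4-(tert-butyldimethylsilyloxy)phenyl]prop-2-enoic acid, via silyl ester silyl ether 13 (not isolated)
Conditions: t-BuMe2SiCl (2.5 equiv), imidazole, DMF, 20 °C; then AcOH–THF–H2O, 20 °C
Reagents that add atoms: tert-butyldimethylsilyl chloride, CC(C)(C)[Si](C)(C)Cl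
Why: Silylation of phenol and acid followed by selective hydrolysis of the far more labile silyl ester in aqueous acetic acid, to which the aryl silyl ether and the E-alkene are stable.

Step 8
Reactants: 11 diol; 14 (E)-3-[4-(tert-butyldimethylsilyloxy)phenyl]prop-2-enoic acid (1.0 equiv)
Product: 15 [(2S,3R,4R)-2-Ar-4-[(S)-Ar(hydroxy)methyl]oxolan-3-yl]methyl (E)-3-[4-(tert-butyldimethylsilyloxy)phenyl]prop-2-enoate
Conditions: DCC, DMAP (cat.), CH2Cl2, 0 °C
Reagents that add atoms: none
Why: Steglich esterification; with one equivalent of acid at 0 °C the primary C9 hydroxyl should react much faster than the hindered secondary benzylic C7' hydroxyl, and the neutral medium avoids ionisation at C7'.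

Step 9
Reactants: 15 tris-silyl ester
Product: 16 [(2S,3R,4R)-2-(4-hydroxy-3-methoxyphenyl)-4-[(S)-hydroxy(4-hydroxy-3-methoxyphenyl)methyl]oxolan-3-yl]methyl (E)-3-(4-hydroxyphenyl)prop-2-enoate
Conditions: Bu4NF, AcOH, THF, 0 °C
Reagents that add atoms: none
Why: Fluoride cleavage of the three aryl silyl ethers; the AcOH buffer keeps the phenols protonated, so the cinnamate ester should not be cleaved and no quinone methide should form from the 4-hydroxybenzylic alcohol.

## Compound list

1 | succinic anhydride | O=C1CCC(=O)O1 | starting material
2 | 2,5-bis(trimethylsilyloxy)furan | C[Si](C)(C)Oc1ccc(O[Si](C)(C)C)o1 | intermediate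
3 | vanillin | COc1cc(C=O)ccc1O | starting material
4 | 4-(tert-butyldimethylsilyloxy)-3-methoxybenzaldehyde | COc1cc(C=O)ccc1O[Si](C)(C)C(C)(C)C | intermediate
5 | (3S)-3-[(S)-Ar(trimethylsilyloxy)methyl]-5-(trimethylsilyloxy)furan-2(3H)-one | COc1cc([C@@H](O[Si](C)(C)C)[C@@H]2C=C(O[Si](C)(C)C)OC2=O)ccc1O[Si](C)(C)C(C)(C)C | intermediate
6 | (3S,4S)-3,4-bis[(S)-Ar(trimethylsilyloxy)methyl]oxolane-2,5-dione (trans anhydride) | COc1cc([C@@H](O[Si](C)(C)C)[C@H]2C(=O)OC(=O)[C@@H]2[C@H](O[Si](C)(C)C)c3ccc(O[Si](C)(C)C(C)(C)C)c(OC)c3)ccc1O[Si](C)(C)C(C)(C)C | intermediate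
7 | (2S,3S,4S)-2-Ar-4-[(S)-Ar(hydroxy)methyl]-5-oxooxolane-3-carboxylic acid | COc1cc([C@@H](O)[C@H]2C(=O)O[C@H](c3ccc(O[Si](C)(C)C(C)(C)C)c(OC)c3)[C@H]2C(=O)O)ccc1O[Si](C)(C)C(C)(C)C | intermediate
8 | (1S,4S,5S,8S)-4,8-di-Ar-3,7-dioxabicyclo[3.3.0]octane-2,6-dione (cis-fused, both aryl groups exo, C2-symmetric) | COc1cc([C@@H](O3)[C@H]2C(=O)O[C@H](c4ccc(O[Si](C)(C)C(C)(C)C)c(OC)c4)[C@H]2C3=O)ccc1O[Si](C)(C)C(C)(C)C | intermediate
9 | (1S,4S,5S,8S)-4,8-di-Ar-6-hydroxy-3,7-dioxabicyclo[3.3.0]octan-2-one (both anomers at C6) | COc1cc([C@@H](O3)[C@H]2C(O)O[C@H](c4ccc(O[Si](C)(C)C(C)(C)C)c(OC)c4)[C@H]2C3=O)ccc1O[Si](C)(C)C(C)(C)C | intermediate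
10 | (1S,4S,5R,8S)-4,8-di-Ar-3,7-dioxabicyclo[3.3.0]octan-2-one (lactone carbonyl C9, lactone oxygen on C7') | COc1cc([C@@H](O3)[C@H]2CO[C@H](c4ccc(O[Si](C)(C)C(C)(C)C)c(OC)c4)[C@H]2C3=O)ccc1O[Si](C)(C)C(C)(C)C | intermediate
11 | (S)-Ar[(3R,4R,5S)-5-Ar-4-(hydroxymethyl)oxolan-3-yl]methanol | COc1cc([C@@H](O)[C@H]2CO[C@H](c3ccc(O[Si](C)(C)C(C)(C)C)c(OC)c3)[C@H]2CO)ccc1O[Si](C)(C)C(C)(C)C | intermediate
12 | p-coumaric acid | OC(=O)/C=C/c1ccc(O)cc1 | starting material
13 | tert-butyldimethylsilyl (E)-3-[4-(tert-butyldimethylsilyloxy)phenyl]prop-2-enoate | CC(C)(C)[Si](C)(C)OC(=O)/C=C/c1ccc(O[Si](C)(C)C(C)(C)C)cc1 | intermediate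
14 | (E)-3-[4-(tert-butyldimethylsilyloxy)phenyl]prop-2-enoic acid | OC(=O)/C=C/c1ccc(O[Si](C)(C)C(C)(C)C)cc1 | intermediate
15 | [(2S,3R,4R)-2-Ar-4-[(S)-Ar(hydroxy)methyl]oxolan-3-yl]methyl (E)-3-[4-(tert-butyldimethylsilyloxy)phenyl]prop-2-enoate | COc1cc([C@@H](O)[C@H]2CO[C@H](c3ccc(O[Si](C)(C)C(C)(C)C)c(OC)c3)[C@H]2COC(=O)/C=C/c2ccc(O[Si](C)(C)C(C)(C)C)cc2)ccc1O[Si](C)(C)C(C)(C)C | intermediate
16 | [(2S,3R,4R)-2-(4-hydroxy-3-methoxyphenyl)-4-[(S)-hydroxy(4-hydroxy-3-methoxyphenyl)methyl]oxolan-3-yl]methyl (E)-3-(4-hydroxyphenyl)prop-2-enoate (CNP0330050.2) | COc1cc([C@@H](O)[C@H]2CO[C@H](c3ccc(O)c(OC)c3)[C@H]2COC(=O)/C=C/c2ccc(O)cc2)ccc1O | target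

## Step count and risks

Total steps: 9. Longest linear sequence: 7 (steps 1, 3, 4, 5, 6, 8, 9; the same length counted from vanillin through step 2).

**Step 3 (key step, proposed new method).**
- Risk: insufficient or wrong-sense enantiofacial selectivity. The bis(silyloxy)furan is far more nucleophilic than the ketene acetals for which the catalyst is known, so an uncatalysed or silyl-cation-catalysed background reaction can compete.
- Risk: stalling after the first addition if silyl transfer to the aldolate is slow, and protodesilylation of 2 by isopropanol released from the catalyst.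
- Risk: low syn selectivity would divert material into exo,endo bislactones.
- Fallback: from 2 and 4 the known achiral variant is run with stoichiometric TiCl4 in CH2Cl2 at −78 °C and acid work-up. This should give the racemate, that is 8 together with its antipode, the (1R,4R,5R,8R)-bislactone F1. The enantiomers of this rigid C2-symmetric compound are separated by preparative chromatography on a polysaccharide-carbamate chiral stationary phase, and the route is re-entered at 8.

**Step 4.**
- Risk: statistical partition between unreacted 8, lactol 9 and doubly reduced material, because the first reduction does little to slow the second.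
- Fallback: from 8, LiOH (1.0 equiv) in THF–H2O at 0 °C should open one lactone only, since the carboxylate formed repels hydroxide from the second lactone (the principle behind selective mono-hydrolysis of symmetric diesters). This gives the lithium salt of 7, lithium carboxylate F2. After drying, i-Bu2AlH at −78 °C reduces the remaining lactone while the carboxylate is inert. Acidification gives the lactol acid F3, whose C7' hydroxyl and C9 acid re-close spontaneously, and the route is rejoined at 9.

**Step 5.**
- Risk: competing ionisation of the benzylic C7–O bond (or of the benzylic lactone C7'–O bond) by BF3·OEt2, leading to epimerisation at C7 or reductive ring opening, since both aryl groups are electron-rich.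
- Risk: partial loss of an aryl silyl ether.
- Fallback: from 9, NaBH4 in THF–MeOH at 0 °C reduces the lactol through its open hydroxy aldehyde form to the lactone diol F4. Mitsunobu cyclodehydration (PPh3, DIAD, THF, 0 °C) then activates the primary C9' hydroxyl, which the C7 hydroxyl displaces with its own C–O bond untouched. The tetrahydrofuran is closed without a cationic intermediate and the route returns at 10.

**Step 8.**
- Risk: loss of site selectivity (acylation of the C7' hydroxyl as well, or double acylation), and acid-induced cyclodehydration of the 1,4-diol to a furofuran if traces of acid are present.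
- Fallback: from 11, Et3SiCl and imidazole give the bis(triethylsilyl) ether F5. PPTS in MeOH–CH2Cl2 at 0 °C frees only the primary hydroxyl, giving the mono(triethylsilyl) ether F6, and DCC/DMAP with 14 gives the fully silylated ester F7. The fluoride conditions of step 9 then remove the triethylsilyl group together with the three tert-butyldimethylsilyl groups, arriving at 16.

## Further compounds

F1 | step 3 | (1R,4R,5R,8R)-4,8-di-Ar-3,7-dioxabicyclo[3.3.0]octane-2,6-dione (enantiomer of 8) | COc1cc([C@H](O3)[C@@H]2C(=O)O[C@@H](c4ccc(O[Si](C)(C)C(C)(C)C)c(OC)c4)[C@@H]2C3=O)ccc1O[Si](C)(C)C(C)(C)C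
F2 | step 4 | lithium (2S,3S,4S)-2-Ar-4-[(S)-Ar(hydroxy)methyl]-5-oxooxolane-3-carboxylate | COc1cc([C@@H](O)[C@H]2C(=O)O[C@H](c3ccc(O[Si](C)(C)C(C)(C)C)c(OC)c3)[C@H]2C(=O)[O-])ccc1O[Si](C)(C)C(C)(C)C.[Li+]
F3 | step 4 | (2S,3S,4S)-2-Ar-5-hydroxy-4-[(S)-Ar(hydroxy)methyl]oxolane-3-carboxylic acid (both anomers at C5) | COc1cc([C@@H](O)[C@H]2C(O)O[C@H](c3ccc(O[Si](C)(C)C(C)(C)C)c(OC)c3)[C@H]2C(=O)O)ccc1O[Si](C)(C)C(C)(C)C
F4 | step 5 | (3S,4R,5S)-5-Ar-3-[(S)-Ar(hydroxy)methyl]-4-(hydroxymethyl)oxolan-2-one | COc1cc([C@H]3OC(=O)[C@H]([C@H](O)c4ccc(O[Si](C)(C)C(C)(C)C)c(OC)c4)[C@@H]3CO)ccc1O[Si](C)(C)C(C)(C)C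
F5 | step 8 | bis(triethylsilyl) ether of 11 (C9–O and C7'–O silylated) | COc1cc([C@@H](O[Si](CC)(CC)CC)[C@H]2CO[C@H](c3ccc(O[Si](C)(C)C(C)(C)C)c(OC)c3)[C@H]2CO[Si](CC)(CC)CC)ccc1O[Si](C)(C)C(C)(C)C
F6 | step 8 | C7'-O-triethylsilyl ether of 11 with free primary C9 hydroxyl | COc1cc([C@@H](O[Si](CC)(CC)CC)[C@H]2CO[C@H](c3ccc(O[Si](C)(C)C(C)(C)C)c(OC)c3)[C@H]2CO)ccc1O[Si](C)(C)C(C)(C)C
F7 | step 8 | C7'-O-triethylsilyl ether of 15 | COc1cc([C@@H](O[Si](CC)(CC)CC)[C@H]2CO[C@H](c3ccc(O[Si](C)(C)C(C)(C)C)c(OC)c3)[C@H]2COC(=O)/C=C/c2ccc(O[Si](C)(C)C(C)(C)C)cc2)ccc1O[Si](C)(C)C(C)(C)C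
A1 | alternative 1 | cis-fused 4,8-bis[4-(allyloxy)-3-methoxyphenyl]-3,7-dioxabicyclo[3.3.0]octan-2-one, both aryl groups exo, configured as 10 | COc1cc([C@@H](O3)[C@H]2CO[C@H](c4ccc(OCC=C)c(OC)c4)[C@H]2C3=O)ccc1OCC=C
A2 | alternative 1 | (S)-5-[4-(allyloxy)-3-methoxyphenyl]furan-2(5H)-one | COc1cc([C@H]2OC(=O)C=C2)ccc1OCC=C
A3 | alternative 1 | [4-(allyloxy)-3-methoxyphenyl]chloromethyl (trimethylsilyl)methyl ether | C=CCOc1ccc(C(Cl)OC[Si](C)(C)C)cc1OC
A4 | alternative 1 | carbonyl ylide ArCH=O(+)–CH2(−) with Ar = 4-(allyloxy)-3-methoxyphenyl | C=CCOc1ccc(C=[O+][CH2-])cc1OC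
A5 | alternative 2 | cis-fused 2-Ar-7,7-dichloro-3-oxabicyclo[3.2.0]heptan-6-one (carbonyl C9 on C8, CCl2 C7' on C8', aryl exo) | ClC1(Cl)[C@H]2CO[C@H](c3ccc(O[Si](C)(C)C(C)(C)C)c(OC)c3)[C@H]2C1=O
A6 | alternative 2 | (S)-2-Ar-2,5-dihydrofuran | COc1cc([C@H]2OCC=C2)ccc1O[Si](C)(C)C(C)(C)C
A7 | alternative 2 | dichloroketene | ClC(Cl)=C=O
A8 | alternative 3 | (1S,4S,5R,8S)-4,8-di-Ar-3,7-dioxabicyclo[3.3.0]octan-2-one (identical with 10) | COc1cc([C@@H](O3)[C@H]2CO[C@H](c4ccc(O[Si](C)(C)C(C)(C)C)c(OC)c4)[C@H]2C3=O)ccc1O[Si](C)(C)C(C)(C)C
A9 | alternative 3 | methyl 2-Ar-2,5-dihydrofuran-3-carboxylate, aryl-bearing carbon configured as C7 of the target | COC(=O)C1=CCO[C@@H]1c2ccc(O[Si](C)(C)C(C)(C)C)c(OC)c2
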